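**Strategy.** The oxane ring (O1′, spiro C2′, C3′–C6′; locants as in the name of 23) is read as a masked β-hydroxy-δ-lactone. With spiro C2′ at the carboxyl level, C3′–C4′ (CHMe–CHOAc) is an aldol bond tethered through ring oxygen O1′. A SmI2 intramolecular Reformatsky reaction of an acyclic 2-bromopropanoate ester of a β-hydroxy aldehyde closes this ring at C3′–C4′ and sets both carbons in one chelated operation. The lactone carbonyl carbon then becomes the spiro centre by two C–C bond formations: an auxiliary-controlled enolate alkylation (C7) and a biomimetic capture of the oxocarbenium ion by the β-keto-δ-lactone (C4), which closes the 2-oxabicyclo[2.2.2]octane.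

Key step: step 4

Remark on the chemistry: 2-bromopropanoyl bromide is racemic, so 5 and 6 are epimer mixtures at the C–Br carbon; the ketal carbon in 14–16, 19 and 20 and the carbon between the two carbonyls of 20 are drawn without configuration because each is made planar later.

Step 1
Reactants: 1 acetaldehyde; 2 trans-2-butene
Product: 4 (2R,3S)-3-methylpent-4-en-2-ol, via (E)-crotyldiisopinocampheylborane 3 (not isolated)
Conditions: 2, KOt-Bu, n-BuLi, THF, −78 to −45 °C; (−)-Ipc2BOMe [from (+)-α-pinene], −78 °C; BF3·OEt2; 1, −78 °C; NaOH, H2O2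
Reagents that add atoms: none
Why: Asymmetric crotylboration: the (E)-crotylborane reacts through a chair six-membered transition state (anti product) and the isopinocampheyl groups direct attack to the si face of the aldehyde, which should set (2R) and (3S).

Step 2
Reactants: 4 (2R,3S)-3-methylpent-4-en-2-ol
Product: 5 (2R,3S)-3-methylpent-4-en-2-yl 2-bromopropanoate
Conditions: 2-bromopropanoyl bromide, pyridine, CH2Cl2, 0 °C
Reagents that add atoms: 2-bromopropanoyl bromide, CC(Br)C(=O)Br
Why: O-acylation of the secondary alcohol by the acid bromide (nucleophilic acyl substitution); the C–Br centre need not be controlled because it becomes an enolate carbon.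

Step 3
Reactants: 5 (2R,3S)-3-methylpent-4-en-2-yl 2-bromopropanoate
Product: 6 (2R,3R)-3-methyl-4-oxobutan-2-yl 2-bromopropanoate
Conditions: O3, CH2Cl2, −78 °C; then Me2S, −78 °C to rt
Reagents that add atoms: ozone, [O-][O+]=O
Why: Ozonolysis cleaves the only alkene to the aldehyde, and reductive work-up with Me2S (not a phosphine, which could attack the C–Br bond) leaves the α-bromo ester and the epimerisable α-methyl aldehyde intact; 6 is used at once.

Step 4
Reactants: 6 (2R,3R)-3-methyl-4-oxobutan-2-yl 2-bromopropanoate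
Product: 8 (3R,4R,5S,6R)-4-hydroxy-3,5,6-trimethyloxan-2-one, via diiodosamarium enolate 7 (not isolated)
Conditions: SmI2 (2.2 equiv), THF, −78 °C; then 0.1 M HCl
Reagents that add atoms: none
Why: SmI2 reduces the C–Br bond by two single-electron transfers to the trivalent samarium ester enolate 7, which adds to the tethered aldehyde; the closest known reaction type is the SmI2-promoted intramolecular Reformatsky reaction of β-(α-bromoacyloxy) aldehydes and ketones. The six-membered lactone closes in a 6-(enolendo)-exo-trig mode, the enolate C=C lying inside the forming ring and the aldehyde C=O outside it. Samarium bridges the enolate oxygen and the aldehyde oxygen, so the ring-forming chair is fused to a Zimmerman–Traxler chair; this forces the new C4–O bond (lactone locants) axial, trans to the equatorial C6 methyl, while the C5 and C6 methyls already present sit equatorial. The new centre C3 is set by the (Z)-enolate geometry, which places its methyl equatorial and cis to the hydroxyl. Both C–Br epimers of 6 converge on the same enolate, and the one selectivity needed, aldol addition faster than β-elimination of the acyloxy group from the aldehyde, should be secured by the low temperature and the intramolecular chelate.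

Step 5
Reactants: 8 (3R,4R,5S,6R)-4-hydroxy-3,5,6-trimethyloxan-2-one
Product: 9 (3R,4R,5R,6R)-4-[(tert-butyldimethylsilyl)oxy]-3,5,6-trimethyloxan-2-one
Conditions: t-BuMe2SiOTf, 2,6-lutidine, CH2Cl2, 0 °C
Reagents that add atoms: tert-butyldimethylsilyl trifluoromethanesulfonate, CC(C)(C)[Si](C)(C)OS(=O)(=O)C(F)(F)F
Why: Silylation of the hindered axial alcohol with the silyl triflate protects it as a bulky ether that later also shields one face of the ring.

Step 6
Reactants: 9 (3R,4R,5R,6R)-4-[(tert-butyldimethylsilyl)oxy]-3,5,6-trimethyloxan-2-one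
Product: 11 tert-butyl{[(3R,4R,5R,6R)-2,2-dimethoxy-3,5,6-trimethyloxan-4-yl]oxy}dimethylsilane, via O-methyl lactonium tetrafluoroborate 10 (not isolated)
Conditions: Me3O·BF4, CH2Cl2, rt; then NaOMe, MeOH, 0 °C
Reagents that add atoms: trimethyloxonium tetrafluoroborate, C[O+](C)C.F[B-](F)(F)F; sodium methoxide, [Na+].[O-]C
Why: O-methylation of the lactone carbonyl by the Meerwein salt gives the dialkoxycarbenium salt 10, which methoxide quenches to the cyclic ortho ester (classical lactone-to-ortho-ester conversion); no stereocentre is touched.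

Step 7
Reactants: 11 tert-butyl{[(3R,4R,5R,6R)-2,2-dimethoxy-3,5,6-trimethyloxan-4-yl]oxy}dimethylsilane; 12 (4S)-4-benzyl-3-propanoyl-1,3-oxazolidin-2-one
Product: 14 (4S)-4-benzyl-3-[(2R)-2-{(3R,4R,5R,6R)-4-[(tert-butyldimethylsilyl)oxy]-2-methoxy-3,5,6-trimethyloxan-2-yl}propanoyl]-1,3-oxazolidin-2-one, via chlorotitanium enolate 13 (not isolated)
Conditions: 12, TiCl4, i-Pr2NEt, CH2Cl2, 0 °C; then 11, −78 to 0 °C
Reagents that add atoms: none
Why: Lewis-acid-mediated alkylation of the chelated tetravalent titanium (Z)-enolate by the cyclic dialkoxycarbenium ion released from the ortho ester (known for ortho esters and ketals); the electrophile approaches anti to the benzyl group, which should set the new methyl-bearing centre (R) whatever the configuration at the ketal carbon.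

Step 8
Reactants: 14 (4S)-4-benzyl-3-[(2R)-2-{(3R,4R,5R,6R)-4-[(tert-butyldimethylsilyl)oxy]-2-methoxy-3,5,6-trimethyloxan-2-yl}propanoyl]-1,3-oxazolidin-2-one
Product: 15 (2S)-2-{(3R,4R,5R,6R)-4-[(tert-butyldimethylsilyl)oxy]-2-methoxy-3,5,6-trimethyloxan-2-yl}propan-1-ol
Conditions: LiBH4, MeOH (1 equiv), THF, 0 °C
Reagents that add atoms: none
Why: LiBH4 attacks the more electrophilic exocyclic imide carbonyl and reduces it to the primary alcohol, releasing the oxazolidinone and leaving the ketal, the silyl ether and the α-stereocentre untouched.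

Step 9
Reactants: 15 (2S)-2-{(3R,4R,5R,6R)-4-[(tert-butyldimethylsilyl)oxy]-2-methoxy-3,5,6-trimethyloxan-2-yl}propan-1-ol
Product: 16 (2S)-2-{(3R,4R,5R,6R)-4-[(tert-butyldimethylsilyl)oxy]-2-methoxy-3,5,6-trimethyloxan-2-yl}propanal
Conditions: Dess–Martin periodinane, pyridine, CH2Cl2, 0 °C
Reagents that add atoms: none
Why: Dess–Martin oxidation under pyridine buffer gives the α-chiral aldehyde without epimerisation or ketal cleavage; 16 is used directly.

Step 10
Reactants: 12a 4-benzyl-3-propanoyl-1,3-oxazolidin-2-one (the enantiomer that gives the drawn configuration of 17, chosen by trial)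
Product: 17 4-benzyl-3-[(2R)-2-methyl-3-oxopentanoyl]-1,3-oxazolidin-2-one
Conditions: LiN(i-Pr)2, THF, −78 °C; then propanoyl chloride, −78 °C
Reagents that add atoms: propanoyl chloride, CCC(=O)Cl
Why: C-acylation of the chelated (Z)-lithium enolate on the face opposite the benzyl group sets (2R) with the chosen enantiomer of 12a, and the β-keto imide holds this configuration because allylic strain disfavours its enolisation.

Step 11
Reactants: 16 (2S)-2-{(3R,4R,5R,6R)-4-[(tert-butyldimethylsilyl)oxy]-2-methoxy-3,5,6-trimethyloxan-2-yl}propanal; 17 4-benzyl-3-[(2R)-2-methyl-3-oxopentanoyl]-1,3-oxazolidin-2-one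
Product: 19 4-benzyl-3-[(2R,4S,5S,6S)-6-{(3R,4R,5R,6R)-4-[(tert-butyldimethylsilyl)oxy]-2-methoxy-3,5,6-trimethyloxan-2-yl}-5-hydroxy-2,4-dimethyl-3-oxoheptanoyl]-1,3-oxazolidin-2-one, via tin enolate 18 (not isolated)
Conditions: 17 (bearing the one enantiomer of the auxiliary that leads to 19), Sn(OTf)2, Et3N, CH2Cl2, −20 °C; then 16, −78 °C
Reagents that add atoms: none
Why: Aldol addition of the divalent tin (Z)-enolate formed at the ethyl ketone side of 17 through a chelated chair transition state should give the anti,syn adduct (new methyl anti to the methyl of the reagent, new hydroxyl syn to the new methyl), under reagent control and in the anti-Felkin sense that (Z)-enolates prefer with α-methyl aldehydes, which sets C4 (S) and C5 (S) of the heptanoyl chain.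

Step 12
Reactants: 19 4-benzyl-3-[(2R,4S,5S,6S)-6-{(3R,4R,5R,6R)-4-[(tert-butyldimethylsilyl)oxy]-2-methoxy-3,5,6-trimethyloxan-2-yl}-5-hydroxy-2,4-dimethyl-3-oxoheptanoyl]-1,3-oxazolidin-2-one
Product: 20 (5S,6S)-6-[(1S)-1-{(3R,4R,5R,6R)-4-[(tert-butyldimethylsilyl)oxy]-2-methoxy-3,5,6-trimethyloxan-2-yl}ethyl]-3,5-dimethyloxane-2,4-dione
Conditions: i-Pr2NEt, DMAP (cat.), CH2Cl2, 0 °C to rt
Reagents that add atoms: none
Why: The δ-hydroxyl attacks the activated imide carbonyl (6-exo-trig lactonisation) and expels the oxazolidinone, giving the β-keto-δ-lactone whose carbon between the two carbonyls is now freely enolisable.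

Step 13
Reactants: 20 (5S,6S)-6-[(1S)-1-{(3R,4R,5R,6R)-4-[(tert-butyldimethylsilyl)oxy]-2-methoxy-3,5,6-trimethyloxan-2-yl}ethyl]-3,5-dimethyloxane-2,4-dione
Product: 22 (1R,3′R,4S,4′R,5′S,6S,6′R,7S,8S)-4′-hydroxy-3′,4,5′,6,6′,7-hexamethylspiro[2-oxabicyclo[2.2.2]octane-8,2′-oxane]-3,5-dione, via spirocyclic silyl ether 21 (not isolated)
Conditions: HF (48% aq.), MeCN, 0 °C to rt
Reagents that add atoms: none
Why: Acid ionises the tertiary methyl ketal to the cyclic oxocarbenium ion, which the enol of the β-keto-δ-lactone captures at carbon (6-(enolendo)-exo-trig, O-capture being reversible) to form the spiro C–C bond; the tether allows bonding only on the lactone face that carries the side chain (fixing the quaternary bridgehead) and the nucleophile should enter anti to the axial silyloxy group, so that the quaternary carbon ends equatorial on the oxane; HF then removes the silyl group.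

Step 14
Reactants: 22 (1R,3′R,4S,4′R,5′S,6S,6′R,7S,8S)-4′-hydroxy-3′,4,5′,6,6′,7-hexamethylspiro[2-oxabicyclo[2.2.2]octane-8,2′-oxane]-3,5-dione
Product: 23 (1R,3′R,4S,4′R,5′R,6S,6′R,7S,8S)-3′,4,5′,6,6′,7-hexamethyl-3,5-dioxospiro[2-oxabicyclo[2.2.2]octane-8,2′-oxan]-4′-yl acetate (CNP0257416.1)
Conditions: Ac2O, pyridine, DMAP (cat.), CH2Cl2, rt
Reagents that add atoms: acetic anhydride, CC(=O)OC(C)=O
Why: Acetylation of the only free hydroxyl (axial, secondary) under DMAP catalysis gives the target without touching any stereocentre.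

**Compound list**

1 | acetaldehyde | CC=O | starting material
2 | trans-2-butene | C/C=C/C | starting material
3 | (E)-crotyldiisopinocampheylborane, isopinocampheyl groups from (+)-α-pinene | C/C=C/CB([C@@H]1C[C@@H]2C[C@H]([C@H]1C)C2(C)C)[C@@H]1C[C@@H]2C[C@H]([C@H]1C)C2(C)C | intermediate
4 | (2R,3S)-3-methylpent-4-en-2-ol | C[C@@H](O)[C@@H](C)C=C | intermediate
5 | (2R,3S)-3-methylpent-4-en-2-yl 2-bromopropanoate (both C–Br epimers) | C[C@@H](OC(=O)C(C)Br)[C@@H](C)C=C | intermediate
6 | (2R,3R)-3-methyl-4-oxobutan-2-yl 2-bromopropanoate (both C–Br epimers) | C[C@@H](OC(=O)C(C)Br)[C@@H](C)C=O | intermediate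
7 | diiodosamarium (Z)-enolate of 6 (trivalent samarium) | C/C=C(\O[Sm](I)I)O[C@H](C)[C@@H](C)C=O | intermediate
8 | (3R,4R,5S,6R)-4-hydroxy-3,5,6-trimethyloxan-2-one | C[C@H]1OC(=O)[C@H](C)[C@H](O)[C@@H]1C | intermediate
9 | (3R,4R,5R,6R)-4-[(tert-butyldimethylsilyl)oxy]-3,5,6-trimethyloxan-2-one | C[C@H]1OC(=O)[C@H](C)[C@H](O[Si](C)(C)C(C)(C)C)[C@@H]1C | intermediate
10 | O-methyl lactonium tetrafluoroborate of 9 | C[C@H]1[O+]=C(OC)[C@H](C)[C@H](O[Si](C)(C)C(C)(C)C)[C@@H]1C.F[B-](F)(F)F | intermediate
11 | tert-butyl{[(3R,4R,5R,6R)-2,2-dimethoxy-3,5,6-trimethyloxan-4-yl]oxy}dimethylsilane | C[C@H]1OC(OC)(OC)[C@H](C)[C@H](O[Si](C)(C)C(C)(C)C)[C@@H]1C | intermediate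
12 | (4S)-4-benzyl-3-propanoyl-1,3-oxazolidin-2-one | CCC(=O)N1[C@@H](Cc2ccccc2)COC1=O | starting material
12a | 4-benzyl-3-propanoyl-1,3-oxazolidin-2-one (one enantiomer; auxiliary drawn without its configuration here and in 17–19) | CCC(=O)N1C(Cc2ccccc2)COC1=O | starting material
13 | trichlorotitanium (Z)-enolate of 12 (tetravalent titanium) | C/C=C(\O[Ti](Cl)(Cl)Cl)N1[C@@H](Cc2ccccc2)COC1=O | intermediate
14 | (4S)-4-benzyl-3-[(2R)-2-{(3R,4R,5R,6R)-4-[(tert-butyldimethylsilyl)oxy]-2-methoxy-3,5,6-trimethyloxan-2-yl}propanoyl]-1,3-oxazolidin-2-one | O=C1OC[C@H](Cc2ccccc2)N1C(=O)[C@H](C)C2(OC)O[C@H](C)[C@@H](C)[C@@H](O[Si](C)(C)C(C)(C)C)[C@H]2C | intermediate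
15 | (2S)-2-{(3R,4R,5R,6R)-4-[(tert-butyldimethylsilyl)oxy]-2-methoxy-3,5,6-trimethyloxan-2-yl}propan-1-ol | OC[C@H](C)C1(OC)O[C@H](C)[C@@H](C)[C@@H](O[Si](C)(C)C(C)(C)C)[C@H]1C | intermediate
16 | (2S)-2-{(3R,4R,5R,6R)-4-[(tert-butyldimethylsilyl)oxy]-2-methoxy-3,5,6-trimethyloxan-2-yl}propanal | O=C[C@H](C)C1(OC)O[C@H](C)[C@@H](C)[C@@H](O[Si](C)(C)C(C)(C)C)[C@H]1C | intermediate
17 | 4-benzyl-3-[(2R)-2-methyl-3-oxopentanoyl]-1,3-oxazolidin-2-one | CCC(=O)[C@@H](C)C(=O)N1C(Cc2ccccc2)COC1=O | intermediate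
18 | divalent tin (Z)-enolate of 17 (triflate as second ligand) | C/C=C(\O[Sn]OS(=O)(=O)C(F)(F)F)[C@@H](C)C(=O)N1C(Cc2ccccc2)COC1=O | intermediate
19 | 4-benzyl-3-[(2R,4S,5S,6S)-6-{(3R,4R,5R,6R)-4-[(tert-butyldimethylsilyl)oxy]-2-methoxy-3,5,6-trimethyloxan-2-yl}-5-hydroxy-2,4-dimethyl-3-oxoheptanoyl]-1,3-oxazolidin-2-one | C[C@@H](C(=O)N1C(Cc2ccccc2)COC1=O)C(=O)[C@@H](C)[C@H](O)[C@H](C)C1(OC)O[C@H](C)[C@@H](C)[C@@H](O[Si](C)(C)C(C)(C)C)[C@H]1C | intermediate
20 | (5S,6S)-6-[(1S)-1-{(3R,4R,5R,6R)-4-[(tert-butyldimethylsilyl)oxy]-2-methoxy-3,5,6-trimethyloxan-2-yl}ethyl]-3,5-dimethyloxane-2,4-dione (C3 enolisable) | O=C1C(C)C(=O)[C@@H](C)[C@H](O1)[C@H](C)C2(OC)O[C@H](C)[C@@H](C)[C@@H](O[Si](C)(C)C(C)(C)C)[C@H]2C | intermediate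
21 | tert-butyldimethylsilyl ether of 22 (spirocyclic silyl ether) | CC(C)(C)[Si](C)(C)O[C@@H]1[C@H](C)[C@@H](C)O[C@@]2([C@@H]1C)[C@@H](C)[C@H]1OC(=O)[C@]2(C)C(=O)[C@H]1C | intermediate
22 | (1R,3′R,4S,4′R,5′S,6S,6′R,7S,8S)-4′-hydroxy-3′,4,5′,6,6′,7-hexamethylspiro[2-oxabicyclo[2.2.2]octane-8,2′-oxane]-3,5-dione | O[C@@H]1[C@H](C)[C@@H](C)O[C@@]2([C@@H]1C)[C@@H](C)[C@H]1OC(=O)[C@]2(C)C(=O)[C@H]1C | intermediate
23 | (1R,3′R,4S,4′R,5′R,6S,6′R,7S,8S)-3′,4,5′,6,6′,7-hexamethyl-3,5-dioxospiro[2-oxabicyclo[2.2.2]octane-8,2′-oxan]-4′-yl acetate | CC(=O)O[C@@H]1[C@H](C)[C@@H](C)O[C@@]2([C@@H]1C)[C@@H](C)[C@H]1OC(=O)[C@]2(C)C(=O)[C@H]1C | target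

**Total step count:** 14. **Longest linear sequence:** 13 steps (steps 1–9 and 11–14); step 10 is a one-step branch.

**The three steps most likely to fail**

Step 7. The enolate may fail to bond to the congested dialkoxycarbenium centre, or the product ketal may lose methanol to an enol ether, which would erase the new stereocentre. The fallback sets out from 9 and uses a far more reactive allylic nucleophile instead of an enolate: CH3CH=CHCH2MgCl (THF, −78 °C) adds once to the lactone to give the lactol F1, which MeOH and pyridinium p-toluenesulfonate at 0 °C lock as the methyl ketal F2. This addition is only substrate-controlled, so the epimers at the allylic carbon would be separated at F2. Ozonolysis (O3, then Me2S) of the correct epimer comes back to the route at 16.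

Step 13. The oxocarbenium ion may lose a proton (epimerising a carbon next to the spiro centre), may rest at the reversible O-capture stage, or may be attacked on the wrong face before the hindered C–C bond forms. The fallback sets out from 20 and separates the events under Lewis-acid control: t-BuMe2SiOTf and Et3N give the silyl enol ether F5, and catalytic Me3SiOTf in CH2Cl2 at −78 °C then effects a Mukaiyama-type intramolecular addition of the enol ether to the ketal-derived oxocarbenium ion. This comes back to the route at 21, which HF·pyridine desilylates to 22.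

Step 11. The Lewis acid may ionise the tertiary ketal, the α-chiral aldehyde may epimerise under the amine, or the facial preferences of reagent and aldehyde may not reinforce each other. The fallback sets out from 16 and uses a boron aldol instead: the (Z)-dibutylboron enolate of 12 (Bu2BOTf, Et3N, CH2Cl2, −78 °C) gives the syn aldol adduct F3 with the same configuration at the carbinol and the adjacent methyl carbon. Propanoic anhydride and DMAP give the propanoate ester F4, and LiN(SiMe3)2 in THF at −78 °C makes the propanoate enolate attack the imide carbonyl (6-exo-trig Claisen-type closure), expelling the oxazolidinone. This comes back to the route at 20.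

**Further compounds**

F1 | step 7 | (3R,4R,5R,6R)-2-[(2S)-but-3-en-2-yl]-4-[(tert-butyldimethylsilyl)oxy]-3,5,6-trimethyloxan-2-ol (formed together with its (2R)-butenyl epimer) | C=C[C@H](C)C1(O)O[C@H](C)[C@@H](C)[C@@H](O[Si](C)(C)C(C)(C)C)[C@H]1C
F2 | step 7 | tert-butyl{[(3R,4R,5R,6R)-2-[(2S)-but-3-en-2-yl]-2-methoxy-3,5,6-trimethyloxan-4-yl]oxy}dimethylsilane | C=C[C@H](C)C1(OC)O[C@H](C)[C@@H](C)[C@@H](O[Si](C)(C)C(C)(C)C)[C@H]1C
F3 | step 11 | (4S)-4-benzyl-3-[(2S,3R,4S)-4-{(3R,4R,5R,6R)-4-[(tert-butyldimethylsilyl)oxy]-2-methoxy-3,5,6-trimethyloxan-2-yl}-3-hydroxy-2-methylpentanoyl]-1,3-oxazolidin-2-one | O=C1OC[C@H](Cc2ccccc2)N1C(=O)[C@@H](C)[C@H](O)[C@H](C)C2(OC)O[C@H](C)[C@@H](C)[C@@H](O[Si](C)(C)C(C)(C)C)[C@H]2C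
F4 | step 11 | O-propanoyl ester of F3 | O=C1OC[C@H](Cc2ccccc2)N1C(=O)[C@@H](C)[C@H](OC(=O)CC)[C@H](C)C2(OC)O[C@H](C)[C@@H](C)[C@@H](O[Si](C)(C)C(C)(C)C)[C@H]2C
F5 | step 13 | 4-O-tert-butyldimethylsilyl enol ether of 20 (5,6-dihydro-2H-pyran-2-one) | O=C1C(C)=C(O[Si](C)(C)C(C)(C)C)[C@@H](C)[C@H](O1)[C@H](C)C2(OC)O[C@H](C)[C@@H](C)[C@@H](O[Si](C)(C)C(C)(C)C)[C@H]2C
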